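**Retrosynthetic overview**
1. The aryl–alkene bond is cut last (Heck reaction), the ester C–O bond before it (acylation of the hindered axial alcohol with an acryloyl unit).
2. The axial alcohol comes from the trans-fused β,γ-unsaturated decalone: the ring-fusion hydrogen by kinetic protonation of the extended dienolate, the carbinol by equatorial hydride delivery.
3. Key disconnection: ring B (C6–C7 bond, isopropyl-bearing stereocentre) by one-carbon ring expansion of a cyclopentanone with the diazoalkane derived from isobutyraldehyde.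
4. The β,γ-unsaturated hydrindanone comes from the conjugated hydrindenone: ring A by aldol condensation, the quaternary centre by asymmetric conjugate addition to 3-methylcyclopentenone.
5. Ring order: five-membered ring (bought) → ring A (annulation) → ring B (five-to-six ring expansion).

Assumption: 2-(3-chloropropyl)-2-methyl-1,3-dioxolane is bought as such (the ethylene-ketal-protected form of 5-chloropentan-2-one); both antipodes of the two chiral ligands are available and the one that gives the stated configuration is used; C-numbers in the text are eudesmane numbers (C10 quaternary, C5 ring-fusion CH, C6 carbinol, C7 isopropyl-bearing).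

**Step 1**
Reactants: 1 3-methylcyclopent-2-en-1-one; 2 2-(3-chloropropyl)-2-methyl-1,3-dioxolane
Product: 6 (3aR)-3a,7-dimethyl-2,3,3a,4,5,6-hexahydro-1H-inden-1-one, via Grignard reagent 3 (not isolated), via ketal ketone 4 (not isolated), via diketone 5 (not isolated)
Conditions: 2, Mg, THF, 55 °C; then 1, Cu(OTf)2 (4 mol%), (S)-1-(1-hydroxy-4-methylpentan-2-yl)-3-mesityl-4,5-dihydroimidazolium hexafluorophosphate (5 mol%), Et2O, −30 °C; then 3 M HCl aq., THF, 60 °C
Reagents that add atoms: none
Why: Copper-catalysed asymmetric conjugate addition of the Grignard reagent to the β-methyl enone (chiral NHC–Cu, face selection by the ligand) sets the quaternary centre as R, and the acid quench removes the ketal and drives the intramolecular aldol condensation of the 1,5-diketone that closes ring A (Robinson-type annulation).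

**Step 2**
Reactants: 6 (3aR)-3a,7-dimethyl-2,3,3a,4,5,6-hexahydro-1H-inden-1-one
Product: 8 (3aR)-3a,7-dimethyl-2,3,3a,4,5,7a-hexahydro-1H-inden-1-one as both 7a-epimers, via potassium dienolate 7 (not isolated)
Conditions: KOtBu (5 equiv), t-BuOH, 25 °C, 1 h, Ar; then poured into 10% aq. AcOH, 0 °C
Reagents that add atoms: none
Why: Deconjugative protonation of Ringold–Malhotra type, in which excess KOtBu gives the thermodynamic extended dienolate by γ-deprotonation of the ring CH2 and fast kinetic α-protonation gives the β,γ-unsaturated ketone; the new ring-fusion centre is not controlled here and is reset in step 5.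

**Step 3**
Reactants: 9 2-methylpropanal
Product: 10 (2-methylpropylidene)hydrazine
Conditions: N2H4·H2O (5 equiv), Et2O, 0 °C to rt; dried over KOH, distilled, stored cold
Reagents that add atoms: hydrazine hydrate, NN.O
Why: Hydrazone formation by condensation, with excess hydrazine suppressing the azine; no stereocentre is formed.

**Step 4**
Reactants: 8 (3aR)-3a,7-dimethyl-2,3,3a,4,5,7a-hexahydro-1H-inden-1-one as both 7a-epimers; 10 (2-methylpropylidene)hydrazine
Product: 12 (2S,4aR)-4a,8-dimethyl-2-(propan-2-yl)-3,4,4a,5,6,8a-hexahydronaphthalen-1(2H)-one as both 8a-epimers, via 1-diazo-2-methylpropane 11 (not isolated)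
Conditions: 10, activated MnO2, CH2Cl2, −20 °C, filtered cold over 4 Å sieves; added over 1 h to 8, Sc(OTf)3 (10 mol%), chiral 2,6-bis(4-phenyl-4,5-dihydro-1,3-oxazol-2-yl)pyridine (12 mol%, enantiomer giving the 2S ketone), CH2Cl2–toluene, −78 °C
Reagents that add atoms: none
Why: Proposed new method: the non-stabilised diazoalkane 11 adds through carbon to the Sc-bound ketone and, in a Tiffeneau–Demjanov-type 1,2-shift, the unhindered C8 methylene migrates anti to the leaving N2 in preference to the tertiary allylic C5, which expands the cyclopentanone to the cyclohexanone of ring B with the isopropyl group in place; because the shift is stereospecific (inversion at the diazo carbon), the chiral Sc(OTf)3–pybox Lewis acid that selects one face of the diazo carbon should fix C7 as S for either ring-fusion epimer, and the neutral conditions at −78 °C leave this α-centre and the β,γ-alkene untouched; the closest known reaction type is the Sc(OTf)3-catalysed homologation of simple cycloalkanones with diazoalkanes (enantioselective with aryldiazomethanes), not yet shown for a chiral β,γ-unsaturated bicyclic ketone with an α-branched alkyldiazomethane under catalyst-controlled diastereoselection.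

**Step 5**
Reactants: 12 (2S,4aR)-4a,8-dimethyl-2-(propan-2-yl)-3,4,4a,5,6,8a-hexahydronaphthalen-1(2H)-one as both 8a-epimers
Product: 15 (1R,2S,4aR,8aR)-4a,8-dimethyl-2-(propan-2-yl)-1,2,3,4,4a,5,6,8a-octahydronaphthalen-1-ol, via potassium dienolate 13 (not isolated), via trans-ketone 14 (not isolated)
Conditions: KN(SiMe3)2 (1.1 equiv), THF, −78 °C, 30 min; AcOH (1.1 equiv) in THF, −78 °C; then LiBH(s-Bu)3 (1.5 equiv), −78 to −20 °C; H2O
Reagents that add atoms: none
Why: Kinetic enolate formation and protonation followed by Selectride reduction, in which KN(SiMe3)2 removes only the doubly activated (α-keto and allylic) C5 proton and leaves C7 alone, α-protonation of the extended dienolate opposite the axial angular methyl gives the trans-fused ketone (5α-H), and the bulky hydride then attacks equatorially from the same α-face (the axial path is blocked by the 1,3-diaxial methyl) to give the axial 6β-alcohol cis to the isopropyl group.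

**Step 6**
Reactants: 15 (1R,2S,4aR,8aR)-4a,8-dimethyl-2-(propan-2-yl)-1,2,3,4,4a,5,6,8a-octahydronaphthalen-1-ol; 16 prop-2-enoyl chloride
Product: 17 (1R,2S,4aR,8aR)-4a,8-dimethyl-2-(propan-2-yl)-1,2,3,4,4a,5,6,8a-octahydronaphthalen-1-yl prop-2-enoate
Conditions: Et3N (3 equiv), DMAP (0.2 equiv), CH2Cl2, 0 °C to rt
Reagents that add atoms: none
Why: DMAP-catalysed O-acylation of the hindered axial alcohol by the small, reactive acyl chloride, with the carbinol configuration retained because only the O–H bond reacts.

**Step 7**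
Reactants: 17 (1R,2S,4aR,8aR)-4a,8-dimethyl-2-(propan-2-yl)-1,2,3,4,4a,5,6,8a-octahydronaphthalen-1-yl prop-2-enoate; 18 4-iodophenol
Product: 19 (1R,2S,4aR,8aR)-4a,8-dimethyl-2-(propan-2-yl)-1,2,3,4,4a,5,6,8a-octahydronaphthalen-1-yl (2E)-3-(4-hydroxyphenyl)prop-2-enoate
Conditions: Pd(OAc)2 (5 mol%), P(o-tol)3 (10 mol%), Et3N (2 equiv), MeCN, 80 °C
Reagents that add atoms: none
Why: Mizoroki–Heck arylation of the acrylate β-carbon, which tolerates the free phenol, gives only the E-alkene by syn insertion and syn β-hydride elimination, and leaves the hindered trisubstituted ring alkene untouched.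

**Compound list**
1 | 3-methylcyclopent-2-en-1-one | CC1=CC(=O)CC1 | starting material
2 | 2-(3-chloropropyl)-2-methyl-1,3-dioxolane | CC1(CCCCl)OCCO1 | starting material
3 | [3-(2-methyl-1,3-dioxolan-2-yl)propyl]magnesium chloride | CC1(CCC[Mg]Cl)OCCO1 | intermediate
4 | (3R)-3-methyl-3-[3-(2-methyl-1,3-dioxolan-2-yl)propyl]cyclopentan-1-one | CC1(CCC[C@]2(C)CCC(=O)C2)OCCO1 | intermediate
5 | (3R)-3-methyl-3-(4-oxopentyl)cyclopentan-1-one | CC(=O)CCC[C@]1(C)CCC(=O)C1 | intermediate
6 | (3aR)-3a,7-dimethyl-2,3,3a,4,5,6-hexahydro-1H-inden-1-one | CC1=C2C(=O)CC[C@@]2(C)CCC1 | intermediate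
7 | potassium (3aR)-3a,7-dimethyl-3,3a,4,5-tetrahydro-2H-inden-1-olate (extended dienolate of 6) | CC1=CCC[C@]2(C)CCC([O-])=C12.[K+] | intermediate
8 | (3aR)-3a,7-dimethyl-2,3,3a,4,5,7a-hexahydro-1H-inden-1-one, mixture of 7a-epimers (centre left open) | CC1=CCC[C@]2(C)CCC(=O)C12 | intermediate
9 | 2-methylpropanal | CC(C)C=O | starting material
10 | (2-methylpropylidene)hydrazine | CC(C)C=NN | intermediate
11 | 1-diazo-2-methylpropane | CC(C)C=[N+]=[N-] | intermediate
12 | (2S,4aR)-4a,8-dimethyl-2-(propan-2-yl)-3,4,4a,5,6,8a-hexahydronaphthalen-1(2H)-one, mixture of 8a-epimers (centre left open) | CC1=CCC[C@]2(C)CC[C@@H](C(C)C)C(=O)C12 | intermediate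
13 | potassium (2S,4aR)-4a,8-dimethyl-2-(propan-2-yl)-2,3,4,4a,5,6-hexahydronaphthalen-1-olate (extended dienolate of 12) | CC1=CCC[C@]2(C)CC[C@@H](C(C)C)C([O-])=C12.[K+] | intermediate
14 | (2S,4aR,8aR)-4a,8-dimethyl-2-(propan-2-yl)-3,4,4a,5,6,8a-hexahydronaphthalen-1(2H)-one (trans-fused) | CC1=CCC[C@]2(C)CC[C@@H](C(C)C)C(=O)[C@@H]12 | intermediate
15 | (1R,2S,4aR,8aR)-4a,8-dimethyl-2-(propan-2-yl)-1,2,3,4,4a,5,6,8a-octahydronaphthalen-1-ol | CC1=CCC[C@]2(C)CC[C@@H](C(C)C)[C@@H](O)[C@@H]12 | intermediate
16 | prop-2-enoyl chloride | C=CC(=O)Cl | starting material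
17 | (1R,2S,4aR,8aR)-4a,8-dimethyl-2-(propan-2-yl)-1,2,3,4,4a,5,6,8a-octahydronaphthalen-1-yl prop-2-enoate | CC1=CCC[C@]2(C)CC[C@@H](C(C)C)[C@@H](OC(=O)C=C)[C@@H]12 | intermediate
18 | 4-iodophenol | Oc1ccc(I)cc1 | starting material
19 | (1R,2S,4aR,8aR)-4a,8-dimethyl-2-(propan-2-yl)-1,2,3,4,4a,5,6,8a-octahydronaphthalen-1-yl (2E)-3-(4-hydroxyphenyl)prop-2-enoate | CC1=CCC[C@]2(C)CC[C@@H](C(C)C)[C@@H](OC(=O)/C=C/c3ccc(O)cc3)[C@@H]12 | target

**Step count and risks**
Total steps: 7. Longest linear sequence: 6 (steps 1, 2, 4, 5, 6, 7 from compound 1); step 3 is a one-step branch.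

Step 4 is the most likely to fail, because the migration regiochemistry and the catalyst control at C7 are unproven. Its fallback uses known reactions only, sets out from 6 and comes back at 14. Ring expansion of 6 with Me3SiCHN2 and BF3·OEt2 (CH2Cl2, −78 °C, alkyl migration), followed by K2CO3/MeOH desilylation, gives (4aR)-4a,8-dimethyl-3,4,4a,5,6,7-hexahydronaphthalen-1(2H)-one F5. Its kinetic α′-enolate (LiN(i-Pr)2, THF–DMPU, −78 °C) is alkylated with 2-iodopropane to (4aR)-4a,8-dimethyl-2-(propan-2-yl)-3,4,4a,5,6,7-hexahydronaphthalen-1(2H)-one F6 as a mixture of 2-epimers. Deconjugation as in step 2 (KOtBu/t-BuOH, then cold AcOH) gives 14 together with (2R,4aR,8aR)-4a,8-dimethyl-2-(propan-2-yl)-3,4,4a,5,6,8a-hexahydronaphthalen-1(2H)-one F7. The mixture is reduced with LiBH(s-Bu)3 as in step 5; F7, with its axial isopropyl group, should react more slowly and is removed by chromatography. This fallback does not control C7 (thermodynamic ratio about 3:1 at best), so material is lost to separation.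

Step 2 is the second risk, because the β,γ-unsaturated cyclopentanone 8 may revert to 6 or form the exocyclic methylene isomer. The fallback sets out from 1 and comes back at 8. Conjugate addition of but-3-enylmagnesium bromide to 1 (the Cu(OTf)2/NHC system of step 1, Me3SiCl trap) gives (R)-{[3-(but-3-en-1-yl)-3-methylcyclopent-1-en-1-yl]oxy}trimethylsilane F3. MeLi releases the regiodefined lithium enolate, and α-alkenylation with 2-bromopropene (Ni(cod)2, 1,3-bis(2,6-diisopropylphenyl)imidazolium chloride) gives (3R)-3-(but-3-en-1-yl)-3-methyl-2-(prop-1-en-2-yl)cyclopentan-1-one F4. Ring-closing metathesis with the second-generation Grubbs catalyst closes ring A with the alkene already in the β,γ-position and gives 8.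

Step 1 is the third risk, because Grignard additions to a five-membered β-methyl enone often give moderate enantioselectivity and conversion. The fallback reverses the roles of the two carbon groups, sets out from 3 and comes back at 4. Grignard reagent 3 is added to 3-(2-methylpropoxy)cyclopent-2-en-1-one F1 (made from cyclopentane-1,3-dione, 2-methylpropan-1-ol and TsOH). Cold dilute acid work-up gives 3-[3-(2-methyl-1,3-dioxolan-2-yl)propyl]cyclopent-2-en-1-one F2 (Stork–Danheiser transposition). Copper-catalysed asymmetric conjugate addition of AlMe3 (Cu(OTf)2, chiral phosphoramidite, Et2O, −30 °C) gives 4, which goes into the acid annulation of step 1.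

**Further compounds**
F1 | step 1 | 3-(2-methylpropoxy)cyclopent-2-en-1-one | CC(C)COC1=CC(=O)CC1
F2 | step 1 | 3-[3-(2-methyl-1,3-dioxolan-2-yl)propyl]cyclopent-2-en-1-one | CC1(CCCC2=CC(=O)CC2)OCCO1
F3 | step 2 | (R)-{[3-(but-3-en-1-yl)-3-methylcyclopent-1-en-1-yl]oxy}trimethylsilane | C=CCC[C@]1(C)CCC(O[Si](C)(C)C)=C1
F4 | step 2 | (3R)-3-(but-3-en-1-yl)-3-methyl-2-(prop-1-en-2-yl)cyclopentan-1-one, mixture of 2-epimers | C=CCC[C@]1(C)CCC(=O)C1C(C)=C
F5 | step 4 | (4aR)-4a,8-dimethyl-3,4,4a,5,6,7-hexahydronaphthalen-1(2H)-one | CC1=C2C(=O)CCC[C@@]2(C)CCC1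
F6 | step 4 | (4aR)-4a,8-dimethyl-2-(propan-2-yl)-3,4,4a,5,6,7-hexahydronaphthalen-1(2H)-one, mixture of 2-epimers | CC1=C2C(=O)C(C(C)C)CC[C@@]2(C)CCC1
F7 | step 4 | (2R,4aR,8aR)-4a,8-dimethyl-2-(propan-2-yl)-3,4,4a,5,6,8a-hexahydronaphthalen-1(2H)-one | CC1=CCC[C@]2(C)CC[C@H](C(C)C)C(=O)[C@@H]12
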